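Ring A is carried as a saturated ketone: the C2–Br and C6–Br bonds are made alpha to a carbonyl and the ring is aromatised in the same operation. This exploits the ring A pattern of bromines at C2 and C6 flanking the C1 hydroxyl with the ether oxygen para at C4, which a symmetric 4-substituted cyclohexanone delivers on fourfold alpha-bromination and twofold loss of HBr. The precursor is 4-(2,4,5-tribromo-3,6-dimethoxyphenoxy)cyclohexanone, ring B already hexasubstituted and its hydroquinone oxygens capped as methyl ethers; its ether bond comes from Mitsunobu substitution at sp3 carbon. A last ring A bromination at C3/C5 and BBr3 demethylation complete the target.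

Key step: step 4

Remark: the target and all intermediates are achiral (C4 of each cyclohexane intermediate lies on a mirror plane). Ring B is a para-hydroquinone in the target, so it stays as its dimethyl ether until the last use of Br2 and cannot be oxidised to a quinone.

Step 1
Reactants: 1 2,5-dimethoxyphenol; 2 bromine
Product: 3 3,4,6-tribromo-2,5-dimethoxyphenol
Conditions: Br2 (3.3 equiv), AcOH, 15 → 45 °C; Na2S2O3 aq. quench
Reagents that add atoms: bromine (compound 2), BrBr
Why: Electrophilic aromatic bromination: every free ring position (C3, C4, C6) is ortho or para to a hydroxyl or methoxyl donor, so exhaustive bromination should fill all three and can give only one hexasubstituted product.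

Step 2
Reactants: 3 3,4,6-tribromo-2,5-dimethoxyphenol; 4 1,4-dioxaspiro[4.5]decan-8-ol
Product: 5 8-(2,4,5-tribromo-3,6-dimethoxyphenoxy)-1,4-dioxaspiro[4.5]decane
Conditions: PPh3, DIAD, THF, 0 → 45 °C
Reagents that add atoms: none
Why: Mitsunobu etherification: the tribromophenol is acidic enough to protonate the PPh3–DIAD betaine and its phenoxide displaces the alkoxyphosphonium group at the secondary sp3 carbon by SN2, the carbinol carbon lying on a mirror plane so that inversion creates no stereocenter.

Step 3
Reactants: 5 8-(2,4,5-tribromo-3,6-dimethoxyphenoxy)-1,4-dioxaspiro[4.5]decane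
Product: 6 4-(2,4,5-tribromo-3,6-dimethoxyphenoxy)cyclohexan-1-one
Conditions: 2 M aq. HCl, THF, 40 °C
Reagents that add atoms: water, O
Why: Acid-catalysed ketal hydrolysis releases the ketone, while the aryl methyl ethers, the secondary alkyl aryl ether and the aryl bromides are inert to dilute aqueous acid.

Step 4
Reactants: 6 4-(2,4,5-tribromo-3,6-dimethoxyphenoxy)cyclohexan-1-one; 2 bromine
Product: 9 2,6-dibromo-4-(2,4,5-tribromo-3,6-dimethoxyphenoxy)phenol, via tetrabromoketone 7 (not isolated), via dibromodienone 8 (not isolated)
Conditions: Br2 (4.2 equiv), AcOH, cat. HBr, 20 → 40 °C; evaporate; then Li2CO3, LiBr, DMF, 100 °C; dilute aq. HCl work-up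
Reagents that add atoms: bromine (compound 2), BrBr
Why: Acid-catalysed enolisation toward either alpha carbon and capture of the enol by Br2, repeated four times, should convert 6 into the 2,2,6,6-tetrabromoketone 7, since C2 and C6 are the only enolisable carbons of the symmetric ketone. Carbonate in DMF then removes HBr twice, across C2–C3 and across C5–C6, giving the cross-conjugated 2,6-dibromodienone 8, whose C4 hydrogen shifts to the carbonyl oxygen so that ring A becomes the 2,6-dibromophenol 9. The closest known reaction type is the conversion of cyclohexanones into 2,6-dihalophenols through 2,2,6,6-tetrahalocyclohexanones, combined with Li2CO3/LiBr dehydrobromination of alpha-bromoketones. No ring is closed and no stereocenter is formed: the existing six-membered ring is aromatised, and C4 gives up its hydrogen only in the final tautomerisation, so the C4–O bond is retained. The selectivity needed is positional, bromine at C2 and C6 only, and it is secured by the carbonyl, which activates no other carbon, and by ring B, which has no free position and no free hydroxyl to be oxidised.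

Step 5
Reactants: 9 2,6-dibromo-4-(2,4,5-tribromo-3,6-dimethoxyphenoxy)phenol; 2 bromine
Product: 10 2,3,6-tribromo-4-(2,4,5-tribromo-3,6-dimethoxyphenoxy)phenol
Conditions: Br2 (1.05 equiv), anhydrous AcOH, 25 → 45 °C, dark; Na2S2O3 aq. quench
Reagents that add atoms: bromine (compound 2), BrBr
Why: Electrophilic aromatic bromination: ring A of 9 has only two hydrogens (C3 and C5), equivalent and ortho to the ether oxygen, so one equivalent of Br2 can give a single monobromide, the first bromine slowing a second entry and hexasubstituted ring B being unable to react.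

Step 6
Reactants: 10 2,3,6-tribromo-4-(2,4,5-tribromo-3,6-dimethoxyphenoxy)phenol
Product: 11 2,3,5-tribromo-6-(2,3,5-tribromo-4-hydroxyphenoxy)benzene-1,4-diol (target)
Conditions: BBr3 (5 equiv), CH2Cl2, −78 °C → rt; then H2O, Na2S2O4 aq. wash, under argon
Reagents that add atoms: none
Why: BBr3 demethylation of aryl methyl ethers: boron coordinates each methoxy oxygen and bromide removes the methyl group by SN2, leaving the diaryl ether and all C–Br bonds intact, and the borates are hydrolysed on reductive aqueous work-up to free the hydroquinone without oxidation.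

Compound list
1 | 2,5-dimethoxyphenol | COc1ccc(OC)c(O)c1 | starting material
2 | bromine | BrBr | starting material
3 | 3,4,6-tribromo-2,5-dimethoxyphenol | Oc1c(OC)c(Br)c(Br)c(OC)c1Br | intermediate
4 | 1,4-dioxaspiro[4.5]decan-8-ol | OC1CCC2(CC1)OCCO2 | starting material
5 | 8-(2,4,5-tribromo-3,6-dimethoxyphenoxy)-1,4-dioxaspiro[4.5]decane | COc1c(Br)c(Br)c(OC)c(OC2CCC3(CC2)OCCO3)c1Br | intermediate
6 | 4-(2,4,5-tribromo-3,6-dimethoxyphenoxy)cyclohexan-1-one | O=C1CCC(Oc2c(OC)c(Br)c(Br)c(OC)c2Br)CC1 | intermediate
7 | 2,2,6,6-tetrabromo-4-(2,4,5-tribromo-3,6-dimethoxyphenoxy)cyclohexan-1-one | O=C1C(Br)(Br)CC(Oc2c(OC)c(Br)c(Br)c(OC)c2Br)CC1(Br)Br | intermediate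
8 | 2,6-dibromo-4-(2,4,5-tribromo-3,6-dimethoxyphenoxy)cyclohexa-2,5-dien-1-one | O=C1C(Br)=CC(Oc2c(OC)c(Br)c(Br)c(OC)c2Br)C=C1Br | intermediate
9 | 2,6-dibromo-4-(2,4,5-tribromo-3,6-dimethoxyphenoxy)phenol | Oc1c(Br)cc(Oc2c(OC)c(Br)c(Br)c(OC)c2Br)cc1Br | intermediate
10 | 2,3,6-tribromo-4-(2,4,5-tribromo-3,6-dimethoxyphenoxy)phenol | Oc1c(Br)cc(Oc2c(OC)c(Br)c(Br)c(OC)c2Br)c(Br)c1Br | intermediate
11 | 2,3,5-tribromo-6-(2,3,5-tribromo-4-hydroxyphenoxy)benzene-1,4-diol | Oc1c(Br)cc(Oc2c(O)c(Br)c(Br)c(O)c2Br)c(Br)c1Br | target

Total step count: 6
Longest linear sequence: 6 steps (1 → 3 → 5 → 6 → 9 → 10 → 11); alcohol 4 and bromine 2 enter as purchased materials.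

Steps most likely to fail

Step 4. Three processes could hurt it:
- the fourth alpha-bromination may stall;
- positive bromine may be lost reductively from the geminal dibromides during the carbonate stage;
- the HBr formed may slowly cleave the secondary alkyl aryl ether.

Each would lead to mixtures of under-brominated phenols. The fallback sets out from 6 and aromatises first without installing halogen. Catalytic I2 in DMSO at about 100 °C, a known dehydrogenative aromatisation of cyclohexanones with DMSO as terminal oxidant, should give 4-(2,4,5-tribromo-3,6-dimethoxyphenoxy)phenol F1. Its para position is blocked, so Br2 (2.05 equiv) in AcOH/CH2Cl2 at 0 °C → rt should dibrominate both positions ortho to the hydroxyl. The fallback comes back to the route at 9.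

Step 5. Bromine may attack ipso at C4, para to the free hydroxyl, which would oxidatively expel the aryloxy group, or a second bromine may enter at C5. The fallback sets out from 9 and caps the hydroxyl first. MeI and K2CO3 in acetone should give 1,3-dibromo-2-methoxy-5-(2,4,5-tribromo-3,6-dimethoxyphenoxy)benzene F2. With no free hydroxyl, no dienone can form, and the ring is less reactive, so one bromination should be easier to stop. NBS (1.0 equiv) in trifluoroacetic acid with catalytic H2SO4 should then give 1,3,4-tribromo-2-methoxy-5-(2,4,5-tribromo-3,6-dimethoxyphenoxy)benzene F3. BBr3 in CH2Cl2 removes all three methyl groups at once, and the fallback comes back to the route at 11.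

Step 2. The activated secondary alcohol may eliminate to the cyclohexene faster than the doubly ortho-substituted phenoxide can substitute. The fallback sets out from 4 and uses a preformed electrophile. MsCl and Et3N in CH2Cl2 at 0 °C should give 1,4-dioxaspiro[4.5]decan-8-yl methanesulfonate F4. Heating F4 with phenol 3 and Cs2CO3 in DMF at 80 °C is a Williamson-type SN2 displacement by a weakly basic caesium phenoxide. The fallback comes back to the route at 5.

Further compounds
F1 | step 4 | 4-(2,4,5-tribromo-3,6-dimethoxyphenoxy)phenol | Oc1ccc(Oc2c(OC)c(Br)c(Br)c(OC)c2Br)cc1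
F2 | step 5 | 1,3-dibromo-2-methoxy-5-(2,4,5-tribromo-3,6-dimethoxyphenoxy)benzene | COc1c(Br)cc(Oc2c(OC)c(Br)c(Br)c(OC)c2Br)cc1Br
F3 | step 5 | 1,3,4-tribromo-2-methoxy-5-(2,4,5-tribromo-3,6-dimethoxyphenoxy)benzene | COc1c(Br)cc(Oc2c(OC)c(Br)c(Br)c(OC)c2Br)c(Br)c1Br
F4 | step 2 | 1,4-dioxaspiro[4.5]decan-8-yl methanesulfonate | CS(=O)(=O)OC1CCC2(CC1)OCCO2
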